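## Retrosynthetic overview

1. The 2‑substituted acrolein comes from Mannich α‑methylenation of a C7 CH2CHO group, itself from oxidative cleavage of a C7 allyl group; the C4 ester is cut to the C4 alcohol and (2E,4R)‑2,4‑dimethyloct‑2‑enoic acid (Evans methylation, Wittig).
2. The C4 hydroxyl comes from peracid γ‑hydroxylation of the octalone dienol ether; the C7 allyl group from kinetic enolate alkylation trans to the angular methyl.
3. The C1 carboxyl comes from hydroboration/oxidation of an exocyclic methylene made from the saturated ketone of (S)‑Wieland–Miescher ketone, with the enone masked as a dithiolane.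
4. Key C–C bond: intermolecular Michael addition of 2‑methylcyclohexane‑1,3‑dione to methyl vinyl ketone, which joins the two fragments and creates the quaternary carbon.
5. Ring order: ring B is the ring of the starting dione; ring A (the enone ring) is closed second by the L‑proline aldol condensation, which fixes the absolute configuration.

Assumption: locants follow the octahydronaphthalene‑1‑carboxylic acid numbering of the target (C1 carboxyl carbon, C4 acyloxy carbon, C4a=C5 alkene, C6 ketone, C7 side‑chain carbon, C8a methyl‑bearing carbon); ring A = C4a–C8a enone ring, ring B = C1–C4 ring.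

## Route

Step 1
Reactants: 1 2‑methylcyclohexane‑1,3‑dione; 2 methyl vinyl ketone (but‑3‑en‑2‑one)
Product: 3 2‑methyl‑2‑(3‑oxobutyl)cyclohexane‑1,3‑dione
Conditions: H2O, AcOH (cat.), hydroquinone (cat.), 75 °C
Reagents that add atoms: none
Why: Intermolecular Michael addition of the enolised 1,3‑dione to the vinyl ketone forms the C8–C8a bond and the quaternary carbon; the product is still achiral because its two ring carbonyls are enantiotopic.

Step 2
Reactants: 3 2‑methyl‑2‑(3‑oxobutyl)cyclohexane‑1,3‑dione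
Product: 5 (S)‑8a‑methyl‑3,4,8,8a‑tetrahydronaphthalene‑1,6(2H,7H)‑dione [(S)‑Wieland–Miescher ketone], via cis‑ketol 4 (not isolated)
Conditions: L‑proline (5 mol %), DMSO, 35 °C; recrystallisation (Et2O/hexane) to ≥98% ee
Reagents that add atoms: none
Why: Hajos–Parrish–Eder–Sauer–Wiechert enamine aldol in which the proline enamine of the side‑chain ketone attacks one enantiotopic ring carbonyl through the acid‑directed transition state, fixing the 8aS quaternary centre, and dehydration of the ketol closes ring A as the enone.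

Step 3
Reactants: 5 (S)‑Wieland–Miescher ketone
Product: 6 (4a'S)‑4a'‑methyl‑4',4a',7',8'‑tetrahydro‑3'H‑spiro[1,3‑dithiolane‑2,2'‑naphthalen]‑5'(6'H)‑one (the C6 dithiolane of 5; C1 ketone free)
Conditions: HSCH2CH2SH (1.05 equiv), p‑toluenesulfonic acid (cat.), AcOH, rt
Reagents that add atoms: ethane‑1,2‑dithiol, SCCS
Why: Acid‑catalysed thioketalisation is chemoselective for the enone carbonyl because the saturated ketone is neopentyl, the alkene does not migrate and the stereocentre is untouched.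

Step 4
Reactants: 6 enone dithiolane
Product: 7 C1‑methylidene analogue of 6 (C1=CH2 in place of C1=O; 8aR by CIP, same spatial arrangement)
Conditions: Ph3PCH3Br, KOt‑Bu, THF, 0 °C → reflux
Reagents that add atoms: methyltriphenylphosphonium bromide, C[P+](c1ccccc1)(c1ccccc1)c1ccccc1.[Br-]
Why: Wittig methylenation of the hindered, non‑conjugated C1 ketone while the dithiolane keeps the enone out of play; the quaternary centre is unaffected.

Step 5
Reactants: 7 exocyclic alkene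
Product: 9 primary alcohol with C1–CH2OH cis to the 8a‑methyl (1S,8aR; dithiolane retained), via alkylborane 8 (not isolated)
Conditions: 9‑BBN‑H, THF, 0 °C → rt; then NaOH, H2O2, H2O, 0 °C
Reagents that add atoms: 9‑borabicyclo[3.3.1]nonane, B1C2CCCC1CCC2 (its boron stands in 8 only); hydrogen peroxide, OO (gives the oxygen of 9)
Why: Brown hydroboration–oxidation in which 9‑BBN adds anti‑Markovnikov to the 1,1‑disubstituted alkene only and from the face opposite the adjacent axial 8a‑methyl, so C1–H ends trans and CH2OH cis to the methyl (1S), and the C–B bond is oxidised with retention.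

Step 6
Reactants: 9 hydroxymethyl dithiolane
Product: 10 (4aR,5S)‑5‑(hydroxymethyl)‑4a‑methyl‑4,4a,5,6,7,8‑hexahydronaphthalen‑2(3H)‑one
Conditions: MeI (excess), CaCO3, MeCN/H2O (4:1), 55 °C
Reagents that add atoms: water, O (the ketone oxygen)
Why: Alkylative dithioketal hydrolysis (S‑methylation makes sulfur a leaving group and water delivers the carbonyl oxygen) under near‑neutral conditions that leave the primary alcohol and the C1 centre alone.

Step 7
Reactants: 10 hydroxymethyl enone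
Product: 12 (1S,8aR)‑8a‑methyl‑6‑oxo‑1,2,3,4,6,7,8,8a‑octahydronaphthalene‑1‑carboxylic acid, via aldehyde 11 (not isolated)
Conditions: PhI(OAc)2 (2.2 equiv), 2,2,6,6‑tetramethylpiperidin‑1‑oxyl (cat.), MeCN/H2O (1:1), rt
Reagents that add atoms: water, O (second oxygen of the carboxyl group)
Why: Oxoammonium oxidation in wet acetonitrile takes the primary alcohol through the aldehyde hydrate to the acid without base, so the epimerisable C1 centre is kept and the enone is not touched.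

Step 8
Reactants: 12 enone acid
Product: 13 tert‑butyl (1S,8aR)‑8a‑methyl‑6‑oxo‑1,2,3,4,6,7,8,8a‑octahydronaphthalene‑1‑carboxylate
Conditions: Cl3CC(=NH)Ot‑Bu (2.5 equiv), BF3·OEt2 (cat.), CH2Cl2/cyclohexane, rt
Reagents that add atoms: tert‑butyl 2,2,2‑trichloroacetimidate, CC(C)(C)OC(=N)C(Cl)(Cl)Cl
Why: Acid‑catalysed tert‑butyl transfer from the trichloroacetimidate alkylates the carboxyl oxygen, so hindrance at C1 does not matter and no stereocentre is involved.

Step 9
Reactants: 13 enone tert‑butyl ester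
Product: 14 tert‑butyl (1S,7R,8aR)‑8a‑methyl‑6‑oxo‑7‑(prop‑2‑en‑1‑yl)‑1,2,3,4,6,7,8,8a‑octahydronaphthalene‑1‑carboxylate
Conditions: LiN(i‑Pr)2 (1.1 equiv), THF, −78 °C; then allyl bromide, DMPU, −78 → −30 °C
Reagents that add atoms: allyl bromide, C=CCBr
Why: Kinetic cross‑conjugated lithium enolate formation at C7 and SN2 alkylation anti to the axial 8a‑methyl give the 7‑allyl group trans to it (7R), which is also the equatorial, thermodynamically preferred epimer.

Step 10
Reactants: 14 7‑allyl enone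
Product: 15 tert‑butyl (1S,7R,8aR)‑6‑methoxy‑8a‑methyl‑7‑(prop‑2‑en‑1‑yl)‑1,2,3,7,8,8a‑hexahydronaphthalene‑1‑carboxylate
Conditions: HC(OMe)3, p‑toluenesulfonic acid (cat.), MeOH/THF, rt; Et3N quench
Reagents that add atoms: trimethyl orthoformate, COC(OC)OC
Why: Acid‑catalysed enol etherification with the orthoformate as water scavenger gives the conjugated heteroannular dienol ether (C4=C4a, C5=C6), as with steroidal enones, and C7 is not part of the diene.

Step 11
Reactants: 15 dienol ether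
Product: 16 tert‑butyl (1S,4R,7R,8aR)‑4‑hydroxy‑8a‑methyl‑6‑oxo‑7‑(prop‑2‑en‑1‑yl)‑1,2,3,4,6,7,8,8a‑octahydronaphthalene‑1‑carboxylate
Conditions: mCPBA (1.05 equiv), 1,4‑dioxane/H2O (9:1), 0 °C
Reagents that add atoms: mCPBA, OOC(=O)c1cccc(Cl)c1 (hydroxyl oxygen); water, O (ketone oxygen)
Why: Peracid γ‑hydroxylation of the dienol ether (vinylogous Rubottom‑type oxidation) in which the electron‑rich diene terminus C4 reacts far faster than the monosubstituted allyl alkene, axial attack puts the oxygen on the face of the 8a‑methyl (4R) as in the 6β‑hydroxylation of steroidal dienol ethers, and loss of methanol returns the enone.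

Step 12
Reactants: 17 (R)‑4‑benzyloxazolidin‑2‑one; 18 hexanoyl chloride
Product: 19 (R)‑4‑benzyl‑3‑hexanoyloxazolidin‑2‑one
Conditions: n‑BuLi, THF, −78 °C; then 18, −78 °C → 0 °C
Reagents that add atoms: none
Why: N‑acylation of the lithiated Evans oxazolidinone with the acid chloride; the auxiliary stereocentre is untouched.

Step 13
Reactants: 19 N‑hexanoyl oxazolidinone
Product: 20 (R)‑4‑benzyl‑3‑[(R)‑2‑methylhexanoyl]oxazolidin‑2‑one
Conditions: NaN(SiMe3)2, THF, −78 °C; then MeI, −78 °C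
Reagents that add atoms: iodomethane, CI
Why: Evans asymmetric alkylation in which the chelated sodium Z‑enolate is methylated on the face opposite the benzyl group, giving the (R)‑2‑methylhexanoyl centre; the minor diastereomer is removed by chromatography.

Step 14
Reactants: 20 methylated imide
Product: 21 (R)‑2‑methylhexan‑1‑ol
Conditions: LiBH4, MeOH (1 equiv), Et2O, 0 °C
Reagents that add atoms: none
Why: Reductive cleavage of the imide at the exocyclic carbonyl releases the primary alcohol without touching the α‑stereocentre and returns the auxiliary.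

Step 15
Reactants: 21 (R)‑2‑methylhexan‑1‑ol
Product: 23 ethyl (2E,4R)‑2,4‑dimethyloct‑2‑enoate, via (R)‑2‑methylhexanal 22 (not isolated)
Conditions: PhI(OAc)2 (1.1 equiv), 2,2,6,6‑tetramethylpiperidin‑1‑oxyl (cat.), CH2Cl2, rt; then Ph3P=C(CH3)CO2Et, rt → 40 °C
Reagents that add atoms: ethyl 2‑(triphenylphosphoranylidene)propanoate, CCOC(=O)C(C)=P(c1ccccc1)(c1ccccc1)c1ccccc1
Why: Oxoammonium oxidation to the labile α‑branched aldehyde is followed in the same flask by Wittig olefination with the stabilised ylide, which gives the trisubstituted (E)‑enoate without epimerising the adjacent stereocentre.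

Step 16
Reactants: 23 ethyl enoate
Product: 24 (2E,4R)‑2,4‑dimethyloct‑2‑enoic acid
Conditions: LiOH·H2O, THF/MeOH/H2O, 40 °C; then 1 M HCl
Reagents that add atoms: lithium hydroxide, [Li+].[OH-] (carboxyl OH oxygen)
Why: Saponification of the hindered ethyl ester by acyl–oxygen cleavage; hydroxide does not deprotonate the γ‑position, so alkene geometry and stereocentre are kept.

Step 17
Reactants: 16 C4 alcohol; 24 (2E,4R)‑2,4‑dimethyloct‑2‑enoic acid
Product: 26 tert‑butyl (1S,4R,7R,8aR)‑4‑{[(2E,4R)‑2,4‑dimethyloct‑2‑enoyl]oxy}‑8a‑methyl‑6‑oxo‑7‑(prop‑2‑en‑1‑yl)‑1,2,3,4,6,7,8,8a‑octahydronaphthalene‑1‑carboxylate, via mixed anhydride 25 (not isolated)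
Conditions: 24, 2,4,6‑Cl3C6H2COCl, Et3N, toluene, rt; then 16, 4‑(dimethylamino)pyridine, toluene, rt → 40 °C
Reagents that add atoms: 2,4,6‑trichlorobenzoyl chloride, O=C(Cl)c1c(Cl)cc(Cl)cc1Cl (its acyl group stands in 25 only)
Why: Yamaguchi esterification in which 4‑(dimethylamino)pyridine attacks the less hindered enoyl carbonyl of the mixed anhydride and the acylpyridinium acylates the hindered axial alcohol with retention at C4, since only the O–H bond is broken.

Step 18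
Reactants: 26 tert‑butyl ester
Product: 27 (1S,4R,7R,8aR)‑4‑{[(2E,4R)‑2,4‑dimethyloct‑2‑enoyl]oxy}‑8a‑methyl‑6‑oxo‑7‑(prop‑2‑en‑1‑yl)‑1,2,3,4,6,7,8,8a‑octahydronaphthalene‑1‑carboxylic acid
Conditions: CF3CO2H/CH2Cl2 (1:4), 0 °C → rt
Reagents that add atoms: none
Why: Acidolysis of the tert‑butyl ester through the tert‑butyl cation frees the acid before any acid‑sensitive aldehyde is present, and the allylic ester, made electron‑poor by the enone, does not ionise.

Step 19
Reactants: 27 allyl acid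
Product: 29 (1S,4R,7S,8aR)‑4‑{[(2E,4R)‑2,4‑dimethyloct‑2‑enoyl]oxy}‑8a‑methyl‑6‑oxo‑7‑(2‑oxoethyl)‑1,2,3,4,6,7,8,8a‑octahydronaphthalene‑1‑carboxylic acid, via vicinal diol 28 (not isolated)
Conditions: OsO4 (2 mol %), NaIO4 (4 equiv), 2,6‑lutidine, 1,4‑dioxane/H2O (3:1), rt
Reagents that add atoms: osmium tetroxide, O=[Os](=O)(=O)=O (catalytic; gives both oxygens of 28, one of which stays in 29); sodium periodate, [Na+].[O-]I(=O)(=O)=O (restores the osmium oxide)
Why: Lemieux–Johnson oxidation in which OsO4 dihydroxylates only the terminal alkene (the enone and enoate alkenes are electron‑poor and hindered) and periodate cleaves the diol to the aldehyde, leaving C7 unaffected.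

Step 20
Reactants: 29 keto aldehyde acid
Product: 31 (1S,4R,7S,8aR)‑4‑{[(2E,4R)‑2,4‑dimethyloct‑2‑enoyl]oxy}‑8a‑methyl‑6‑oxo‑7‑(3‑oxoprop‑1‑en‑2‑yl)‑1,2,3,4,6,7,8,8a‑octahydronaphthalene‑1‑carboxylic acid (target), via Mannich base 30 (not isolated)
Conditions: CH2=NMe2+ I− (3 equiv), Et3N (5 equiv), CH2Cl2, rt; pH 3 buffer work‑up
Reagents that add atoms: N,N‑dimethylmethyleneiminium iodide, C=[N+](C)C.[I-] (its CH2 stays; the NMe2 group stands in 30 only)
Why: Mannich reaction of the aldehyde enol with the preformed iminium salt at the only unhindered α‑carbon, then β‑elimination of dimethylamine, gives the 2‑substituted acrolein, and C7 stays in (or equilibrates to) the equatorial 7S configuration trans to the 8a‑methyl.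

## Compound list

1 | 2‑methylcyclohexane‑1,3‑dione | CC1C(=O)CCCC1=O | starting material
2 | methyl vinyl ketone (but‑3‑en‑2‑one) | CC(=O)C=C | starting material
3 | 2‑methyl‑2‑(3‑oxobutyl)cyclohexane‑1,3‑dione | CC(=O)CCC1(C)C(=O)CCCC1=O | intermediate
4 | (4aS,8aS)‑4a‑hydroxy‑8a‑methyloctahydronaphthalene‑1,6‑dione (cis‑ketol, OH and CH3 cis) | C1C[C@@]2(C)[C@@](O)(CC1=O)CCCC2=O | intermediate (not isolated)
5 | (S)‑8a‑methyl‑3,4,8,8a‑tetrahydronaphthalene‑1,6(2H,7H)‑dione, (S)‑Wieland–Miescher ketone | C1C[C@@]2(C)C(=CC1=O)CCCC2=O | intermediate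
6 | (4a'S)‑4a'‑methyl‑4',4a',7',8'‑tetrahydro‑3'H‑spiro[1,3‑dithiolane‑2,2'‑naphthalen]‑5'(6'H)‑one (C6 dithiolane of 5) | C1C[C@@]2(C)C(=CC13SCCS3)CCCC2=O | intermediate
7 | C1‑methylidene analogue of 6 (8aR) | C1C[C@@]2(C)C(=CC13SCCS3)CCCC2=C | intermediate
8 | B‑alkyl‑9‑BBN adduct of 7 (boron on the exocyclic CH2, C1–H trans to the 8a‑methyl) | C1C[C@@]2(C)C(=CC13SCCS3)CCC[C@@H]2CB4C5CCCC4CCC5 | intermediate (not isolated)
9 | (1S,8aR) primary alcohol, C1–CH2OH cis to 8a‑CH3, C6 dithiolane retained | C1C[C@@]2(C)C(=CC13SCCS3)CCC[C@@H]2CO | intermediate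
10 | (4aR,5S)‑5‑(hydroxymethyl)‑4a‑methyl‑4,4a,5,6,7,8‑hexahydronaphthalen‑2(3H)‑one | C1C[C@@]2(C)C(=CC1=O)CCC[C@@H]2CO | intermediate
11 | (1S,8aR)‑8a‑methyl‑6‑oxo‑1,2,3,4,6,7,8,8a‑octahydronaphthalene‑1‑carbaldehyde | C1C[C@@]2(C)C(=CC1=O)CCC[C@@H]2C=O | intermediate (not isolated)
12 | (1S,8aR)‑8a‑methyl‑6‑oxo‑1,2,3,4,6,7,8,8a‑octahydronaphthalene‑1‑carboxylic acid | C1C[C@@]2(C)C(=CC1=O)CCC[C@@H]2C(=O)O | intermediate
13 | tert‑butyl (1S,8aR)‑8a‑methyl‑6‑oxo‑1,2,3,4,6,7,8,8a‑octahydronaphthalene‑1‑carboxylate | C1C[C@@]2(C)C(=CC1=O)CCC[C@@H]2C(=O)OC(C)(C)C | intermediate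
14 | tert‑butyl (1S,7R,8aR)‑8a‑methyl‑6‑oxo‑7‑(prop‑2‑en‑1‑yl)‑1,2,3,4,6,7,8,8a‑octahydronaphthalene‑1‑carboxylate | C=CC[C@@H]1C[C@@]2(C)C(=CC1=O)CCC[C@@H]2C(=O)OC(C)(C)C | intermediate
15 | tert‑butyl (1S,7R,8aR)‑6‑methoxy‑8a‑methyl‑7‑(prop‑2‑en‑1‑yl)‑1,2,3,7,8,8a‑hexahydronaphthalene‑1‑carboxylate | C=CC[C@@H]1C[C@@]2(C)C(C=C1OC)=CCC[C@@H]2C(=O)OC(C)(C)C | intermediate
16 | tert‑butyl (1S,4R,7R,8aR)‑4‑hydroxy‑8a‑methyl‑6‑oxo‑7‑(prop‑2‑en‑1‑yl)‑1,2,3,4,6,7,8,8a‑octahydronaphthalene‑1‑carboxylate | C=CC[C@@H]1C[C@@]2(C)C(=CC1=O)[C@H](O)CC[C@@H]2C(=O)OC(C)(C)C | intermediate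
17 | (R)‑4‑benzyloxazolidin‑2‑one | O=C1N[C@H](Cc2ccccc2)CO1 | starting material
18 | hexanoyl chloride | CCCCCC(=O)Cl | starting material
19 | (R)‑4‑benzyl‑3‑hexanoyloxazolidin‑2‑one | CCCCCC(=O)N1[C@H](Cc2ccccc2)COC1=O | intermediate
20 | (R)‑4‑benzyl‑3‑[(R)‑2‑methylhexanoyl]oxazolidin‑2‑one | CCCC[C@@H](C)C(=O)N1[C@H](Cc2ccccc2)COC1=O | intermediate
21 | (R)‑2‑methylhexan‑1‑ol | CCCC[C@@H](C)CO | intermediate
22 | (R)‑2‑methylhexanal | CCCC[C@@H](C)C=O | intermediate (not isolated)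
23 | ethyl (2E,4R)‑2,4‑dimethyloct‑2‑enoate | CCOC(=O)/C(C)=C/[C@H](C)CCCC | intermediate
24 | (2E,4R)‑2,4‑dimethyloct‑2‑enoic acid | OC(=O)/C(C)=C/[C@H](C)CCCC | intermediate
25 | (2E,4R)‑2,4‑dimethyloct‑2‑enoic 2,4,6‑trichlorobenzoic anhydride | O=C(OC(=O)/C(C)=C/[C@H](C)CCCC)c1c(Cl)cc(Cl)cc1Cl | intermediate (not isolated)
26 | tert‑butyl (1S,4R,7R,8aR)‑4‑{[(2E,4R)‑2,4‑dimethyloct‑2‑enoyl]oxy}‑8a‑methyl‑6‑oxo‑7‑(prop‑2‑en‑1‑yl)‑1,2,3,4,6,7,8,8a‑octahydronaphthalene‑1‑carboxylate | C=CC[C@@H]1C[C@@]2(C)C(=CC1=O)[C@H](OC(=O)/C(C)=C/[C@H](C)CCCC)CC[C@@H]2C(=O)OC(C)(C)C | intermediate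
27 | (1S,4R,7R,8aR)‑4‑{[(2E,4R)‑2,4‑dimethyloct‑2‑enoyl]oxy}‑8a‑methyl‑6‑oxo‑7‑(prop‑2‑en‑1‑yl)‑1,2,3,4,6,7,8,8a‑octahydronaphthalene‑1‑carboxylic acid | C=CC[C@@H]1C[C@@]2(C)C(=CC1=O)[C@H](OC(=O)/C(C)=C/[C@H](C)CCCC)CC[C@@H]2C(=O)O | intermediate
28 | 7‑(2,3‑dihydroxypropyl) analogue of 27 (both carbinol epimers) | OCC(O)C[C@@H]1C[C@@]2(C)C(=CC1=O)[C@H](OC(=O)/C(C)=C/[C@H](C)CCCC)CC[C@@H]2C(=O)O | intermediate (not isolated)
29 | (1S,4R,7S,8aR)‑4‑{[(2E,4R)‑2,4‑dimethyloct‑2‑enoyl]oxy}‑8a‑methyl‑6‑oxo‑7‑(2‑oxoethyl)‑1,2,3,4,6,7,8,8a‑octahydronaphthalene‑1‑carboxylic acid | O=CC[C@@H]1C[C@@]2(C)C(=CC1=O)[C@H](OC(=O)/C(C)=C/[C@H](C)CCCC)CC[C@@H]2C(=O)O | intermediate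
30 | 7‑[1‑(dimethylamino)‑3‑oxopropan‑2‑yl] analogue of 29 (Mannich base, both side‑chain epimers) | CN(C)CC(C=O)[C@@H]1C[C@@]2(C)C(=CC1=O)[C@H](OC(=O)/C(C)=C/[C@H](C)CCCC)CC[C@@H]2C(=O)O | intermediate (not isolated)
31 | (1S,4R,7S,8aR)‑4‑{[(2E,4R)‑2,4‑dimethyloct‑2‑enoyl]oxy}‑8a‑methyl‑6‑oxo‑7‑(3‑oxoprop‑1‑en‑2‑yl)‑1,2,3,4,6,7,8,8a‑octahydronaphthalene‑1‑carboxylic acid | C=C(C=O)[C@@H]1C[C@@]2(C)C(=CC1=O)[C@H](OC(=O)/C(C)=C/[C@H](C)CCCC)CC[C@@H]2C(=O)O | target

## Step count and risks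

Total: 20 steps. Longest linear sequence: 15 steps (steps 1–11, then 17–20); the side‑chain acid takes 5 steps (12–16).

Steps most likely to fail:

**Step 5 (facial selectivity of the hydroboration at C1).** The fallback sets out from 6 and comes back at 9. Wittig reaction of 6 with Ph3P=CHOMe (from Ph3P(CH2OMe)Cl and KOt‑Bu, THF, 0 °C → rt) gives the methyl enol ether F1 as an E/Z mixture. Hydrolysis with 2 M HCl/THF, then K2CO3/MeOH, equilibrates the C1 centre; the aldehyde with the formyl group cis to the 8a‑methyl, the (1S,8aR) aldehyde F2, is separated and its epimer is put back into the equilibration. NaBH4 in MeOH at 0 °C reduces it to 9. C1 is then set by equilibration plus separation and recycling, not by the face selectivity of a borane.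

**Step 11 (configuration of the new C4 hydroxyl).** The fallback sets out from 15 and comes back at 26. If the peracid gives mainly the other face, the product is the C4‑epimeric alcohol F3. It is esterified under Mitsunobu conditions with acid 24 (PPh3, diisopropyl azodicarboxylate, toluene, 0 °C → rt). SN2 displacement at C4 inverts the centre while the ester is formed, so 26 is reached directly and step 17 is not needed.

**Step 20 (Mannich methylenation on the free acid, with a product that can isomerise to the conjugated alkylidene).** The fallback sets out from 13 and comes back at 31. The three‑carbon unit is brought in whole by an intermolecular aldol: the lithium enolate of 13 (LiN(i‑Pr)2, THF, −78 °C) adds to 1,1‑dimethoxypropan‑2‑one to give the β‑hydroxy ketone F4. SOCl2/pyridine in CH2Cl2 at −20 °C dehydrates it toward the methyl group to the 2‑propenyl acetal F5; the regiochemistry of this elimination is the weak point of the fallback. The sequence of steps 10, 11 and 17 then gives the dienol ether F6, the 4β‑alcohol F7 and, with 24 through 25, the ester F8. CF3CO2H/CH2Cl2/H2O at 0 °C removes the dimethyl acetal and the tert‑butyl ester together and gives 31.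

## Further compounds

F1 | step 5 | C1=CH–OCH3 enol ether analogue of 6 (E/Z mixture, dithiolane retained) | C1C[C@@]2(C)C(=CC13SCCS3)CCCC2=COC
F2 | step 5 | (1S,8aR) C1‑carbaldehyde with CHO cis to the 8a‑methyl, dithiolane retained | C1C[C@@]2(C)C(=CC13SCCS3)CCC[C@@H]2C=O
F3 | step 11 | tert‑butyl (1S,4S,7R,8aR)‑4‑hydroxy‑8a‑methyl‑6‑oxo‑7‑(prop‑2‑en‑1‑yl)‑1,2,3,4,6,7,8,8a‑octahydronaphthalene‑1‑carboxylate | C=CC[C@@H]1C[C@@]2(C)C(=CC1=O)[C@@H](O)CC[C@@H]2C(=O)OC(C)(C)C
F4 | step 20 | tert‑butyl (1S,7S,8aR)‑7‑(2‑hydroxy‑1,1‑dimethoxypropan‑2‑yl)‑8a‑methyl‑6‑oxo‑1,2,3,4,6,7,8,8a‑octahydronaphthalene‑1‑carboxylate (both carbinol epimers) | COC(OC)C(C)(O)[C@@H]1C[C@@]2(C)C(=CC1=O)CCC[C@@H]2C(=O)OC(C)(C)C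
F5 | step 20 | tert‑butyl (1S,7S,8aR)‑7‑(3,3‑dimethoxyprop‑1‑en‑2‑yl)‑8a‑methyl‑6‑oxo‑1,2,3,4,6,7,8,8a‑octahydronaphthalene‑1‑carboxylate | COC(OC)C(=C)[C@@H]1C[C@@]2(C)C(=CC1=O)CCC[C@@H]2C(=O)OC(C)(C)C
F6 | step 20 | tert‑butyl (1S,7S,8aR)‑7‑(3,3‑dimethoxyprop‑1‑en‑2‑yl)‑6‑methoxy‑8a‑methyl‑1,2,3,7,8,8a‑hexahydronaphthalene‑1‑carboxylate | COC(OC)C(=C)[C@@H]1C[C@@]2(C)C(C=C1OC)=CCC[C@@H]2C(=O)OC(C)(C)C
F7 | step 20 | tert‑butyl (1S,4R,7S,8aR)‑7‑(3,3‑dimethoxyprop‑1‑en‑2‑yl)‑4‑hydroxy‑8a‑methyl‑6‑oxo‑1,2,3,4,6,7,8,8a‑octahydronaphthalene‑1‑carboxylate | COC(OC)C(=C)[C@@H]1C[C@@]2(C)C(=CC1=O)[C@H](O)CC[C@@H]2C(=O)OC(C)(C)C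
F8 | step 20 | tert‑butyl (1S,4R,7S,8aR)‑7‑(3,3‑dimethoxyprop‑1‑en‑2‑yl)‑4‑{[(2E,4R)‑2,4‑dimethyloct‑2‑enoyl]oxy}‑8a‑methyl‑6‑oxo‑1,2,3,4,6,7,8,8a‑octahydronaphthalene‑1‑carboxylate | COC(OC)C(=C)[C@@H]1C[C@@]2(C)C(=CC1=O)[C@H](OC(=O)/C(C)=C/[C@H](C)CCCC)CC[C@@H]2C(=O)OC(C)(C)C
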